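(The readings are calculated for an exercise.)

In the flask c(second substrate) = 0.0500 M stands below c(starting material) = 0.10 M, so if each turnover spends one second substrate, that is the limiting reagent, and I count turnovers against it.

all flasks: enzyme 50 µM

| run | starting material | second substrate | remark |
|---|---|---|---|
| elm | 0.067 M | 0.050 M | run made earlier |
| maple | 0.15 M | 0.050 M | run made earlier |
| flask | 0.10 M | 0.0500 M |  |

| run | time / min | target / % | starting material / % |
|---|---|---|---|
| elm | 3.00 | 10.4 | 90.2 |
| elm | 5.00 | 15.8 | 83.8 |
| elm | 8.00 | 21.9 | 78.7 |
| elm | 12.0 | 27.3 | 73.0 |
| elm | 20.0 | 34.6 | 64.6 |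
| elm | 40.0 | 49.2 | 50.1 |
| maple | 3.00 | 5.4 | 94.6 |
| maple | 5.00 | 8.2 | 91.8 |
| maple | 8.00 | 10.9 | 88.1 |
| maple | 12.0 | 13.8 | 85.5 |
| maple | 20.0 | 19.7 | 81.1 |
| maple | 40.0 | 25.7 | 75.2 |

(readings scatter by 0.5 percentage points)

- apparent order in second substrate when 5.0% of the starting material are converted (percent change of the rate of making target for one percent more second substrate charged)
- apparent order in enzyme when 5.0% of the starting material are converted (percent change of the rate of making target for one percent more enzyme charged)

- no earlier run changes the charge of enzyme; that part of a forecast is a guess
- no earlier run changes the charge of second substrate; that part of a forecast is a guess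

The enzyme at 50 µM has 1000 turnovers in the second-substrate charge, and 100 of them give 5.0% conversion. Both counts fold into one number, the charge ratio 2.00, c(starting material) over c(second substrate). Multiplied by a conversion, it gives the turnover share: the part of the second-substrate charge that has left as target. At the point asked, the flask's share is 0.100, so by this count 0.900 of the flask's second-substrate charge is still there.

Is one number enough? In elm the rate of making target from 20.0 min to 40.0 min is 0.211 of its rate over the first 3.00 min. That is less than the 0.341 of the charge the count leaves at 40.0 min. So in elm a rate in simple proportion to the counted charge doesn't reach the fall read there. No earlier run changes the charge of second substrate or of enzyme, so I give no order of my own.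

The forecast says 0.8 in second substrate, “around 0.8, but no run varied it”, and 1 in enzyme.

    second substrate ⇌ dormant form (K = 2.16, k = 0.00258 s⁻¹)
    ternary complex → enzyme + target (k = 1.51 s⁻¹)
    second substrate + starting complex ⇌ ternary complex (K = 55.5 M⁻¹, k = 3540 M⁻¹ s⁻¹)
    starting material + enzyme ⇌ starting complex (K = 18.0 M⁻¹, k = 945 M⁻¹ s⁻¹)

The flask gives 0.57 in second substrate, so the forecast stands 1.40 times too high there, and 1.1 in enzyme. After 3.00 min the flask holds 54.2% of its second-substrate charge, while the turnover share is 0.150 and the dormant form holds 0.0154 M, which is 30.8% of that charge. In maple the charge ratio is 3.00, and the reading of 25.7% target at 40.0 min gives a turnover share of 0.771.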